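Its constants are assumed.

The vessel is closed and stirred, and its two flasks, gamma and eta, differ in their charge of nucleophile.

    electrophile + nucleophile → acid set free + product (k1 = 0.023 M⁻¹ min⁻¹)
    nucleophile + acid set free ⇌ protonated nucleophile, settled at all times (K2 = 1500 M⁻¹)
    acid set free + free base ⇌ salt of the base, settled at all times (K3 = 410 M⁻¹)
    crystals ⇌ acid set free, rate k4*(cs4 - [acid set free]) while solid is left; crystals form when [acid set free] > cs4 (cs4 = 38 mM, k4 = 0.40 min⁻¹)
    gas ⇌ free base, rate k5*(csat - [free base]) (k5 = 2.6 min⁻¹, csat = 5.8 mM)

| flask | electrophile | nucleophile | gas | time |
|---|---|---|---|---|
| gamma | 0.072 M | 0.180 M | 5.8 mM (held) | 1.0 h |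
| eta | 0.072 M | 0.360 M | 5.8 mM (held) | 1.0 h |

- what is said of acid set free includes crystals
- crystals is a solid; its amount is given per volume of the solution
- at the start none of free base is dissolved
- run time (gamma): 1.0 h

- part of the electrophile that has reacted at the end, gamma
- part of the electrophile that has reacted at the end, eta
- what raising the concentration of nucleophile from its lowest to its highest value here does to the part of the electrophile that has reacted (changes below 5 percentage points count as none) (it rises / no change / it falls)

*What do you count?* Gamma gives 0.248 and eta 0.497. That number is the lifetimes run: the first step's constant times the nucleophile times the time. It is a pseudo-first-order count.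

*And the conversion?* One minus the exponential of minus the count. That gives 22.0 % for gamma and 39.2 % for eta.

*Does the nucleophile stay as charged?* No. In gamma the acid set free goes to the nucleophile rather than to the free base, since 270, reckoned with the nucleophile as charged, stands far above 2.38, reckoned with the free base at saturation. So I reckon two nucleophiles for each electrophile reacted.

*Crystals?* I expect none in gamma. Free acid comes to about 0.0587 mM, far below the solubility of 38 mM.

*Then your count is too high?* Yes. The mean nucleophile lies lower by the conversion times the electrophile charge. Gamma's count shrinks to 0.227 and eta's to 0.458. I commit to 20.3 % for gamma and 36.7 % for eta, a rise of 16 percentage points.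

The forecast says 20.3 % for gamma and 36.7 % for eta, and of the trend, it rises. Its ground is “the nucleophile consumed at double rate”. Its figures and mine match to the digits shown.

The simulation gives 20.3 % for gamma and 36.7 % for eta. From gamma to eta it rises, by 16 points. The forecast stands. A nucleophile charge of 0.132 M or 0.231 M moves gamma's answer by 5 points. The count follows the lower charge: gamma there runs 0.182 lifetimes, or 0.166 at mean nucleophile, which gives 15.3 %.

Now take a neighbour, the eta flask with 0.61 M of nucleophile. Its count is 0.842 lifetimes, or 0.785 at mean nucleophile, which gives 54.4 %. The computed neighbour gives 54.2 %.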